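**Plan**

1. Prostanoid numbering is used. The ring is C8–C12 (C9 = C=O, C10 = C–Cl, C11 = CH, C12 = carbinol carbon), the α-chain is C1–C7 and the ω-chain is C13–C20.
2. Cuts: first C7=C8 (aldol condensation with enal 15). Then C9–C10 and C10–C11 together, so that C10 leaves as :CCl2. Last C12–C13 (allylbarium addition to a cyclobutanone).
3. Enabling feature: the ring segment C9(=O)–C10(Cl)=C11H is the retron of a dichlorocarbene insertion into an enol ether C9=C11. Without C10 the ring is a 3,3-disubstituted cyclobutanone whose mirror plane holds C9 and C12, so C8H2 and C11H2 are enantiotopic.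
4. Forward order: ω-chain onto a commercial four-membered ring, prochiral cyclobutanone 8, enol silane 10, strain-driven 4→5 ring enlargement (the only ring of the target), α-chain by aldol/elimination, desilylation.
5. Stereochemistry: C12 comes from a chiral lithium amide desymmetrisation (step 6) and is not touched afterwards. 14Z comes from (Z)-oct-2-en-1-ol, 5E from cross metathesis, and 7E from the E1cB elimination.

Key step: step 7

Assumption: the sense of induction of the chiral lithium amide on 8 is assigned by analogy with simpler prochiral ketones. If 10 proves to be the mirror image, the equally available (S,S)-amine is used and nothing else changes.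

**Step 1**
Reactants: 1 (Z)-oct-2-en-1-ol
Product: 2 (Z)-1-chlorooct-2-ene
Conditions: PPh3, hexachloroacetone, CH2Cl2, 0 °C
Reagents that add atoms: hexachloroacetone, ClC(Cl)(Cl)C(=O)C(Cl)(Cl)Cl
Why: Appel-type chlorination replaces the activated oxygen of a primary allylic alcohol by SN2 at low temperature, so neither allylic transposition nor Z-to-E leakage should occur.

**Step 2**
Reactants: 2 (Z)-1-chlorooct-2-ene; 3 3-(benzyloxy)cyclobutan-1-one
Product: 5 3-(benzyloxy)-1-[(Z)-oct-2-en-1-yl]cyclobutan-1-ol (both ring diastereomers), via (Z)-oct-2-enylbarium chloride 4 (not isolated)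
Conditions: activated Ba (BaI2, lithium biphenylide, THF, rt); 2, −78 °C; then 3, −78 °C; aq. NH4Cl
Reagents that add atoms: none
Why: In the allylbarium carbonyl allylation, allylic barium reagents made at −78 °C keep their double-bond geometry and attack at the α-carbon, so the linear Z-octenyl carbinol should form instead of the branched γ-adduct typical of Mg or Zn reagents; the cis/trans mixture is harmless because the benzyloxy carbon later becomes the carbonyl.

**Step 3**
Reactants: 5 3-(benzyloxy)-1-[(Z)-oct-2-en-1-yl]cyclobutan-1-ol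
Product: 6 [3-(benzyloxy)-1-[(Z)-oct-2-en-1-yl]cyclobutoxy]triethylsilane
Conditions: TESOTf, 2,6-lutidine, CH2Cl2, −78 → 0 °C
Reagents that add atoms: triethylsilyl triflate, CC[Si](CC)(CC)OS(=O)(=O)C(F)(F)F
Why: Silyl triflate silylation is the standard way to protect a hindered tertiary alcohol, and it blocks the retro-aldol ring opening that a free 3-hydroxycyclobutanone would suffer later.

**Step 4**
Reactants: 6 [3-(benzyloxy)-1-[(Z)-oct-2-en-1-yl]cyclobutoxy]triethylsilane
Product: 7 3-[(Z)-oct-2-en-1-yl]-3-(triethylsilyloxy)cyclobutan-1-ol (both ring diastereomers)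
Conditions: LiDBB, THF, −78 °C; H2O quench at −78 °C
Reagents that add atoms: none
Why: Dissolving-metal-type reductive debenzylation with an arene radical anion cleaves the benzyl ether without touching the isolated Z-alkene or the silyl ether, and the cold quench gives the alkoxide no time for silyl migration.

**Step 5**
Reactants: 7 3-[(Z)-oct-2-en-1-yl]-3-(triethylsilyloxy)cyclobutan-1-ol
Product: 8 3-[(Z)-oct-2-en-1-yl]-3-(triethylsilyloxy)cyclobutan-1-one (achiral, Cs)
Conditions: TPAP (cat.), NMO, 4 Å MS, CH2Cl2, rt
Reagents that add atoms: none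
Why: The Ley–Griffith oxidation is a neutral two-electron oxidation that takes cyclobutanols to cyclobutanones without ring cleavage, and it merges both diastereomers of 7 into one prochiral ketone.

**Step 6**
Reactants: 8 3-[(Z)-oct-2-en-1-yl]-3-(triethylsilyloxy)cyclobutan-1-one
Product: 10 (R)-1,3-bis(triethylsilyloxy)-3-[(Z)-oct-2-en-1-yl]cyclobut-1-ene, via lithium enolate 9 (not isolated)
Conditions: (R,R)-bis(1-phenylethyl)amine, n-BuLi, THF; TESCl (internal quench), 8, −100 °C; cold non-aqueous work-up, product kept below 0 °C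
Reagents that add atoms: chlorotriethylsilane, CC[Si](CC)(CC)Cl
Why: Enantioselective deprotonation with a C2-symmetric chiral lithium amide under internal silyl chloride quench is known for prochiral 3-substituted cyclobutanones; it chooses between the enantiotopic C8H2 and C11H2 groups and so makes C12 a stereocentre, while −100 °C and instant trapping suppress β-elimination and enolate equilibration.

**Step 7**
Reactants: 10 (R)-1,3-bis(triethylsilyloxy)-3-[(Z)-oct-2-en-1-yl]cyclobut-1-ene
Product: 12 (R)-2-chloro-4-[(Z)-oct-2-en-1-yl]-4-(triethylsilyloxy)cyclopent-2-en-1-one, via dichlorobicyclo[2.1.0]pentane adduct 11 (not isolated)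
Conditions: CHCl3 (excess), KOt-Bu (slight excess over 10, slow addition), pentane, −40 → −10 °C; pH 7 buffer
Reagents that add atoms: chloroform, ClC(Cl)Cl
Why: Dichlorocarbene, formed by α-elimination, adds cheletropically to the strained, electron-rich C9=C11 enol double bond to give the 5,5-dichloro-1-siloxybicyclo[2.1.0]pentane 11, in which loss of the endo chloride is concerted with disrotatory 2π-electrocyclic cleavage of the shared C9–C11 bond, and chloride then desilylates the 2-chloro-1-siloxycyclopentenyl cation to give 12. The closest known reaction type is the dihalocarbene one-carbon ring enlargement of cyclic silyl enol ethers to 2-halo-enones, together with the spontaneous cyclopropyl-to-allyl opening of dihalocarbene adducts of cyclobutenes, and release of the strain of both small rings (roughly 50 kcal/mol) should let it run below 0 °C without silver salt or heat. Mode of closure: the five-membered ring is not closed end to end but arises by [2+1] closure of the cyclopropane followed by 4→5 enlargement, with C10 inserted between C9 and C11, so that C9=O, C10–Cl and C10=C11 appear together and in the right places. No lasting stereocentre is formed, because the new centres C9 and C11 of either facial adduct are flattened again so that the facial mixture converges, and the untouched C12 keeps the configuration set in step 6. The step needs chemoselectivity for the enol ether over the C14=C15 Z-alkene, secured by the oxygen donor, the ring strain and the small excess of carbene, and regioselectivity, secured because carbon can enter only where the enol double bond lies. The low temperature also holds back conrotatory opening of the 3-siloxycyclobutene and attack of base or trichloromethanide on 12.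

**Step 8**
Reactants: 13 methyl hex-5-enoate; 14 (E)-but-2-enal (crotonaldehyde, excess)
Product: 15 methyl (E)-7-oxohept-5-enoate
Conditions: Hoveyda–Grubbs II (cat.), CH2Cl2, 40 °C
Reagents that add atoms: none
Why: Olefin cross metathesis of a terminal alkene with an enal partner is selective for the cross product and gives the E-enal under thermodynamic control, which sets the 5E geometry.

**Step 9**
Reactants: 12 (R)-2-chloro-4-[(Z)-oct-2-en-1-yl]-4-(triethylsilyloxy)cyclopent-2-en-1-one; 15 methyl (E)-7-oxohept-5-enoate
Product: 17 methyl (E)-7-{(5R)-3-chloro-5-[(Z)-oct-2-en-1-yl]-2-oxo-5-(triethylsilyloxy)cyclopent-3-en-1-yl}-7-hydroxyhept-5-enoate (mixture at C7 and C8), via lithium cross-conjugated dienolate 16 (not isolated)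
Conditions: LiHMDS, THF, −78 °C; then 15, −78 °C; AcOH quench at −78 °C
Reagents that add atoms: none
Why: In this lithium aldol addition C8 is the only enolisable position of 12, the enolate adds 1,2 to the enal at −78 °C faster than it loses the β-silyloxy group, and the new centres C7 and C8 need no control because step 10 erases them.

**Step 10**
Reactants: 17 aldol adduct (diastereomer mixture)
Product: 19 methyl (5E,7E)-7-{(2S)-4-chloro-2-[(Z)-oct-2-en-1-yl]-5-oxo-2-(triethylsilyloxy)cyclopent-3-en-1-ylidene}hept-5-enoate, via allylic mesylate 18 (not isolated)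
Conditions: MsCl, Et3N (excess), CH2Cl2, −20 → 0 °C
Reagents that add atoms: none
Why: Mesylation followed by E1cB elimination completes the aldol condensation and funnels all diastereomers of 17 through one enolate into the cross-conjugated dienone, in which the 7E geometry should prevail because the Z isomer presses the dienyl chain against the C9 carbonyl oxygen; any minor 7Z isomer is removed by chromatography.

**Step 11**
Reactants: 19 silyl-protected dienone
Product: 20 methyl (5E,7E)-7-{(2S)-4-chloro-2-hydroxy-2-[(Z)-oct-2-en-1-yl]-5-oxocyclopent-3-en-1-ylidene}hept-5-enoate (target)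
Conditions: HF·pyridine, pyridine, THF, 0 °C → rt
Reagents that add atoms: none
Why: Buffered acidic fluoride cleaves only the Si–O bond, so C12 keeps its configuration, and it avoids the basic fluoride sources that would provoke retro-aldol, β-elimination or Michael addition on the dienone.

**Compound list**

| No. | Name | SMILES | Role |
|---|---|---|---|
| 1 | (Z)-oct-2-en-1-ol | CCCCC/C=C\CO | starting material |
| 2 | (Z)-1-chlorooct-2-ene | CCCCC/C=C\CCl | intermediate |
| 3 | 3-(benzyloxy)cyclobutan-1-one | O=C1CC(OCc2ccccc2)C1 | starting material |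
| 4 | (Z)-oct-2-enylbarium chloride | CCCCC/C=C\C[Ba]Cl | intermediate |
| 5 | 3-(benzyloxy)-1-[(Z)-oct-2-en-1-yl]cyclobutan-1-ol (cis/trans mixture) | CCCCC/C=C\CC1(O)CC(OCc2ccccc2)C1 | intermediate |
| 6 | [3-(benzyloxy)-1-[(Z)-oct-2-en-1-yl]cyclobutoxy]triethylsilane (cis/trans mixture) | CCCCC/C=C\CC1(O[Si](CC)(CC)CC)CC(OCc2ccccc2)C1 | intermediate |
| 7 | 3-[(Z)-oct-2-en-1-yl]-3-(triethylsilyloxy)cyclobutan-1-ol (cis/trans mixture) | CCCCC/C=C\CC1(O[Si](CC)(CC)CC)CC(O)C1 | intermediate |
| 8 | 3-[(Z)-oct-2-en-1-yl]-3-(triethylsilyloxy)cyclobutan-1-one | CCCCC/C=C\CC1(O[Si](CC)(CC)CC)CC(=O)C1 | intermediate |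
| 9 | lithium (R)-3-[(Z)-oct-2-en-1-yl]-3-(triethylsilyloxy)cyclobut-1-en-1-olate | CCCCC/C=C\C[C@]1(O[Si](CC)(CC)CC)C=C([O-])C1.[Li+] | intermediate |
| 10 | (R)-1,3-bis(triethylsilyloxy)-3-[(Z)-oct-2-en-1-yl]cyclobut-1-ene | CCCCC/C=C\C[C@]1(O[Si](CC)(CC)CC)C=C(O[Si](CC)(CC)CC)C1 | intermediate |
| 11 | 5,5-dichloro-1,3-bis(triethylsilyloxy)-3-[(Z)-oct-2-en-1-yl]bicyclo[2.1.0]pentane (C12 as in 10, either face at the bridgeheads) | CCCCC/C=C\C[C@]1(O[Si](CC)(CC)CC)C2C(Cl)(Cl)C2(O[Si](CC)(CC)CC)C1 | intermediate |
| 12 | (R)-2-chloro-4-[(Z)-oct-2-en-1-yl]-4-(triethylsilyloxy)cyclopent-2-en-1-one | CCCCC/C=C\C[C@]1(O[Si](CC)(CC)CC)C=C(Cl)C(=O)C1 | intermediate |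
| 13 | methyl hex-5-enoate | C=CCCCC(=O)OC | starting material |
| 14 | (E)-but-2-enal | C/C=C/C=O | starting material |
| 15 | methyl (E)-7-oxohept-5-enoate | O=C/C=C/CCCC(=O)OC | intermediate |
| 16 | lithium cross-conjugated dienolate of 12 | CCCCC/C=C\C[C@]1(O[Si](CC)(CC)CC)C=C(Cl)C([O-])=C1.[Li+] | intermediate |
| 17 | aldol adduct, C12 defined, mixture at C7 and C8 | CCCCC/C=C\C[C@]1(O[Si](CC)(CC)CC)C=C(Cl)C(=O)C1C(O)/C=C/CCCC(=O)OC | intermediate |
| 18 | C7 methanesulfonate of 17 | CCCCC/C=C\C[C@]1(O[Si](CC)(CC)CC)C=C(Cl)C(=O)C1C(OS(C)(=O)=O)/C=C/CCCC(=O)OC | intermediate |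
| 19 | 12-O-triethylsilyl ether of the target (5E,7E,12S,14Z) | CCCCC/C=C\C[C@]1(O[Si](CC)(CC)CC)C=C(Cl)C(=O)/C1=C/C=C/CCCC(=O)OC | intermediate |
| 20 | methyl (5E,7E)-7-{(2S)-4-chloro-2-hydroxy-2-[(Z)-oct-2-en-1-yl]-5-oxocyclopent-3-en-1-ylidene}hept-5-enoate | CCCCC/C=C\C[C@]1(O)C=C(Cl)C(=O)/C1=C/C=C/CCCC(=O)OC | target |

Total step count: 11. Longest linear sequence: 10 (steps 1–7 and 9–11).

**Steps most likely to fail**

**Step 7.** The strained enol silane may ring-open or be desilylated by alkoxide before it captures the carbene, and the base-sensitive chloroenone may be consumed by trichloromethanide.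

The fallback separates ring enlargement from chlorination. It sets out from 10 and returns at 12.
- Cyclopropanation of the enol double bond with Et2Zn/CH2I2 (Simmons–Smith) should give the siloxybicyclo[2.1.0]pentane F1.
- FeCl3 in DMF opens its central bond oxidatively to the 3-chlorocyclopentanone F2.
- NaOAc in MeOH eliminates HCl to give the 4-silyloxycyclopentenone F3.
- Nucleophilic epoxidation (t-BuOOH, Triton B), which ignores the isolated Z-alkene, gives the epoxy ketone F4.
- Pyridinium chloride opens F4 at the α-carbon to the chlorohydrin F5, which loses water to give 12.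

**Step 6.** Discrimination between the two enantiotopic methylene groups may be poor, because both puckered conformers of the 3,3-disubstituted ring are populated.

The fallback replaces desymmetrisation by resolution. It sets out from 8 and returns at 12.
- LDA with internal TESCl gives, by way of the racemic lithium enolate F6, the racemic enol silane F7.
- The conditions of step 7 carry F7 through the racemic dichlorobicyclopentane F8 to the racemic chloroenone F9.
- Preparative HPLC on a polysaccharide chiral phase separates F9 into 12 and its enantiomer F10, which is discarded.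

**Step 2.** Geometry may be lost, or attack may occur at the γ-carbon if the allylbarium species equilibrates, and the ketone may be partly enolised.

The fallback builds the ω-chain stepwise. It sets out from 3 and returns at 6.
- Allylmagnesium bromide adds to 3 to give the allyl carbinol F11.
- TESOTf/2,6-lutidine gives its silyl ether F12.
- Ozonolysis with Me2S work-up gives the aldehyde F13.
- A salt-free Z-selective Wittig reaction with hexyltriphenylphosphonium bromide/NaHMDS at −78 °C gives 6.

**Further compounds**

F1 | step 7 | 1,3-bis(triethylsilyloxy)-3-[(Z)-oct-2-en-1-yl]bicyclo[2.1.0]pentane | CCCCC/C=C\C[C@]1(O[Si](CC)(CC)CC)C2CC2(O[Si](CC)(CC)CC)C1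
F2 | step 7 | 3-chloro-4-[(Z)-oct-2-en-1-yl]-4-(triethylsilyloxy)cyclopentan-1-one | CCCCC/C=C\C[C@]1(O[Si](CC)(CC)CC)C(Cl)CC(=O)C1
F3 | step 7 | (R)-4-[(Z)-oct-2-en-1-yl]-4-(triethylsilyloxy)cyclopent-2-en-1-one | CCCCC/C=C\C[C@]1(O[Si](CC)(CC)CC)C=CC(=O)C1
F4 | step 7 | 2,3-epoxy-4-[(Z)-oct-2-en-1-yl]-4-(triethylsilyloxy)cyclopentan-1-one | CCCCC/C=C\C[C@]1(O[Si](CC)(CC)CC)C2OC2C(=O)C1
F5 | step 7 | 2-chloro-3-hydroxy-4-[(Z)-oct-2-en-1-yl]-4-(triethylsilyloxy)cyclopentan-1-one | CCCCC/C=C\C[C@]1(O[Si](CC)(CC)CC)C(O)C(Cl)C(=O)C1
F6 | step 6 | racemic lithium enolate of 8 | CCCCC/C=C\CC1(O[Si](CC)(CC)CC)C=C([O-])C1.[Li+]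
F7 | step 6 | racemic 1,3-bis(triethylsilyloxy)-3-[(Z)-oct-2-en-1-yl]cyclobut-1-ene | CCCCC/C=C\CC1(O[Si](CC)(CC)CC)C=C(O[Si](CC)(CC)CC)C1
F8 | step 6 | racemic 5,5-dichloro-1,3-bis(triethylsilyloxy)-3-[(Z)-oct-2-en-1-yl]bicyclo[2.1.0]pentane | CCCCC/C=C\CC1(O[Si](CC)(CC)CC)C2C(Cl)(Cl)C2(O[Si](CC)(CC)CC)C1
F9 | step 6 | racemic 2-chloro-4-[(Z)-oct-2-en-1-yl]-4-(triethylsilyloxy)cyclopent-2-en-1-one | CCCCC/C=C\CC1(O[Si](CC)(CC)CC)C=C(Cl)C(=O)C1
F10 | step 6 | (S)-2-chloro-4-[(Z)-oct-2-en-1-yl]-4-(triethylsilyloxy)cyclopent-2-en-1-one | CCCCC/C=C\C[C@@]1(O[Si](CC)(CC)CC)C=C(Cl)C(=O)C1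
F11 | step 2 | 1-allyl-3-(benzyloxy)cyclobutan-1-ol | C=CCC1(O)CC(OCc2ccccc2)C1
F12 | step 2 | [1-allyl-3-(benzyloxy)cyclobutoxy]triethylsilane | C=CCC1(O[Si](CC)(CC)CC)CC(OCc2ccccc2)C1
F13 | step 2 | 2-[3-(benzyloxy)-1-(triethylsilyloxy)cyclobutyl]acetaldehyde | O=CCC1(O[Si](CC)(CC)CC)CC(OCc2ccccc2)C1
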